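A direct plan would keep rings A and B as finished benzene rings and close ring C last. B-ring ketone A3 (from the benzoic acid via diazoketone A2 and Rh2(OAc)4 O–H insertion) would add by aldol reaction to bromo aldehyde A1. Oxidation would give 1,3-diketone A4, CuI/1,10-phenanthroline O-arylation (O1–C8a) the tri-O-benzyl flavonol A5, and hydrogenolysis the target.
Its weakest steps would be:
- the diazoketone/O–H-insertion detour: three operations and a hazardous diazo compound only to place one CH2OBn carbon beside the B-ring carbonyl;
- the bromination of the last C–H of the hexasubstituted A-ring aldehyde: it buys only a leaving group and risks ipso or benzylic attack;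
- the late copper C–O closure at a doubly ortho-substituted bromide of a base-labile 2-alkoxy-1,3-diketone (retro-Claisen cleavage, debromination): the plan's only ring closure, run on its most precious material.

**Plan of the new route**
The route cuts C4a–C5 and C8–C8a of ring A (back to dimethyl squarate and a 4-pyranone metalated at C6) and then C2–C1' (Suzuki coupling). Ring C is bought as pyromeconic acid, ring B is attached to it, and ring A is built last. The enabling feature is that C5–C8 of ring A carry four contiguous oxygens, 5-OH para to 8-OMe with two OMe between, which are the four carbons of a squarate ester, while C4a=C8a is the C5=C6 bond of a 4-pyranone. The ketene carbon becomes the free 5-OH and the methylated carbinol carbon becomes C8. There is no diazoketone, no A-ring bromination and no C–O ring closure: O1–C8a exists from the start and ring B enters as a boronate from C–H borylation.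

Key step: step 7

Assumption: 2,3-dimethoxyphenol, 3-hydroxy-4H-pyran-4-one (pyromeconic acid) and dimethyl squarate are taken as commercial. The target is achiral; the chiral intermediates 10, 11 and 13 are racemic and their stereocentres are destroyed in step 7.

Step 1
Reactants: 1 2,3-dimethoxyphenol
Product: 2 1,2-dimethoxy-3-(methoxymethoxy)benzene
Conditions: MOMCl (1.3 equiv), iPr2NEt (1.6 equiv), CH2Cl2, 0 °C → rt
Reagents that add atoms: chloromethyl methyl ether, COCCl
Why: O-alkylation of the phenol to its methoxymethyl acetal (Williamson-type), a group without aryl C–H bonds that could compete in step 2 and that is removed together with the second MOM group in the last step.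

Step 2
Reactants: 2 1,2-dimethoxy-3-(methoxymethoxy)benzene
Product: 3 2-[3,4-dimethoxy-5-(methoxymethoxy)phenyl]-4,4,5,5-tetramethyl-1,3,2-dioxaborolane
Conditions: B2pin2 (0.7 equiv), [Ir(OMe)(cod)]2 (1.5 mol%; cod = 1,5-cyclooctadiene), 4,4'-di-tert-butyl-2,2'-bipyridine (3 mol%), THF, 80 °C, Ar
Reagents that add atoms: bis(pinacolato)diboron, CC1(C)OB(OC1(C)C)B1OC(C)(C)C(C)(C)O1
Why: Iridium-catalysed, sterically governed aromatic C–H borylation (Hartwig–Miyaura borylation), which in a 1,2,3-trisubstituted benzene should reach only C5, the one C–H without an ortho substituent.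

Step 3
Reactants: 4 3-hydroxy-4H-pyran-4-one (pyromeconic acid)
Product: 5 2-bromo-3-hydroxy-4H-pyran-4-one
Conditions: NBS (1.0 equiv), MeCN, 0 °C → rt, dark
Reagents that add atoms: N-bromosuccinimide, O=C1CCC(=O)N1Br
Why: Electrophilic bromination of the enol at its β-carbon C2, the position beside the hydroxyl group and the ring oxygen that also takes aldehyde and Mannich electrophiles in 3-hydroxy-4-pyranones, with one equivalent of reagent to avoid a second bromination.

Step 4
Reactants: 5 2-bromo-3-hydroxy-4H-pyran-4-one
Product: 6 2-bromo-3-(methoxymethoxy)-4H-pyran-4-one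
Conditions: MOMCl (1.3 equiv), iPr2NEt (1.6 equiv), CH2Cl2, 0 °C
Reagents that add atoms: chloromethyl methyl ether, COCCl
Why: O-alkylation of the acidic enol hydroxyl with a hindered, non-nucleophilic amine base that should not displace the vinylogous acyl bromide.

Step 5
Reactants: 6 2-bromo-3-(methoxymethoxy)-4H-pyran-4-one; 3 2-[3,4-dimethoxy-5-(methoxymethoxy)phenyl]-4,4,5,5-tetramethyl-1,3,2-dioxaborolane
Product: 7 2-[3,4-dimethoxy-5-(methoxymethoxy)phenyl]-3-(methoxymethoxy)-4H-pyran-4-one
Conditions: PdCl2(dppf) (3 mol%; dppf = 1,1'-bis(diphenylphosphino)ferrocene), K3PO4 (2.5 equiv), 1,4-dioxane/H2O 6:1, 80 °C, Ar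
Reagents that add atoms: none
Why: Suzuki–Miyaura coupling that forms C2–C1'; the C2–Br bond is a vinylogous acyl bromide and should add readily to palladium, and phosphate is mild enough to spare the pyranone ring.

Step 6
Reactants: 7 2-[3,4-dimethoxy-5-(methoxymethoxy)phenyl]-3-(methoxymethoxy)-4H-pyran-4-one; 8 dimethyl squarate (3,4-dimethoxycyclobut-3-ene-1,2-dione)
Product: 11 2-[3,4-dimethoxy-5-(methoxymethoxy)phenyl]-3-(methoxymethoxy)-6-(1,2,3-trimethoxy-4-oxocyclobut-2-en-1-yl)-4H-pyran-4-one (racemic), via 6-lithiopyranone 9 (not isolated), via lithium alkoxide of the squarate adduct 10 (not isolated)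
Conditions: LiTMP (lithium 2,2,6,6-tetramethylpiperidide, 1.2 equiv, from 2,2,6,6-tetramethylpiperidine and n-BuLi), THF, −78 °C, slow addition of 7; then 8 (1.3 equiv), −78 °C; then MeOTf (1.5 equiv), −78 → −20 °C; aq. NaHCO3
Reagents that add atoms: methyl trifluoromethanesulfonate, COS(=O)(=O)C(F)(F)F; lithium 2,2,6,6-tetramethylpiperidide, [Li]N1C(C)(C)CCCC1(C)C (lithium of 9 and 10 only)
Why: Proposed new method: LiTMP should remove the C6–H of 7, the only C–H beside the ring oxygen (acidified by O1 and by the polarised vinylogous ester; the corresponding position is the one lithium amides deprotonate in 4-pyridones, 4-quinolones and uracils and that TMP–metal amides can metalate in chromones), while C2 is blocked and slow addition of 7 to the base keeps unmetalated pyranone, the only Michael acceptor, scarce; vinyllithium 9 then adds 1,2 to one of the two equivalent carbonyl groups of 8 and the tertiary alkoxide 10 is O-methylated in situ before it can fragment, the new quaternary centre being racemic and destroyed in step 7; the closest known reaction type is the 1,2-addition of alkenyl- and heteroaryllithiums (including 2-lithiated, carbonyl-masked benzopyranones) to squarate esters with in situ O-alkylation, which has not been shown for a directly lithiated free 4-pyranone.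

Step 7
Reactants: 11 2-[3,4-dimethoxy-5-(methoxymethoxy)phenyl]-3-(methoxymethoxy)-6-(1,2,3-trimethoxy-4-oxocyclobut-2-en-1-yl)-4H-pyran-4-one
Product: 14 5-hydroxy-6,7,8-trimethoxy-3-(methoxymethoxy)-2-[3,4-dimethoxy-5-(methoxymethoxy)phenyl]-4H-chromen-4-one, via (Z)-dienylketene 12 (not isolated), via 4aH-chromene-4,5-dione tautomer 13 (not isolated)
Conditions: toluene (0.02 M, degassed), 110 °C, Ar
Reagents that add atoms: none
Why: On heating, the cyclobutenone opens by conrotatory 4π electrocyclic cleavage of its C(=O)–C(OMe) sigma bond, the donor methoxy group on the sp3 carbon rotating outward so that the pyranonyl group turns inward to give (Z)-dienylketene 12; 12 closes by 6π electrocyclisation between the ketene carbon and pyranone C5 (flavone C4a) to dienone 13, whose doubly activated C4a–H shifts to oxygen to give phenol 14. The closest known reaction type is the thermal ring expansion of 4-aryl-, 4-alkenyl- and 4-heteroaryl-4-alkoxycyclobutenones derived from squarates to para-alkoxyphenols (Moore rearrangement), including benzopyranone-derived cases that lead to xanthones. Ring A is closed as a six-membered carbocycle by disrotatory 6π electrocyclisation (C5–C4a bond), the C8–C8a bond having been made in step 6, and ring C is returned to its pyranone form by the tautomerisation. No stereocentre remains, since the quaternary carbon of 11 becomes the sp2 carbon C8 and the transient C4a centre of 13 is erased by enolisation. The step needs inward rotation of the pyranonyl group, secured by the strong outward preference of the alkoxy donor, and closure at pyranone C5, the only carbon next to the point of attachment that can take part; the 5-OH/8-OMe pattern follows by construction because the ketene carbon becomes the free, carbonyl-chelated phenol and the methylated carbinol carbon becomes C8. High dilution should suppress acylation of the phenol formed by ketene not yet cyclised.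

Step 8
Reactants: 14 5-hydroxy-6,7,8-trimethoxy-3-(methoxymethoxy)-2-[3,4-dimethoxy-5-(methoxymethoxy)phenyl]-4H-chromen-4-one
Product: 15 3,5-dihydroxy-2-(3-hydroxy-4,5-dimethoxyphenyl)-6,7,8-trimethoxy-4H-chromen-4-one (3-demethyldigicitrin)
Conditions: 3 M HCl, MeOH, 50 °C
Reagents that add atoms: none
Why: Acid-catalysed acetal exchange with methanol should remove both MOM groups as dimethoxymethane, while the aryl methyl ethers and the flavonol core are stable to dilute acid.

**Compound list**
1 | 2,3-dimethoxyphenol | COc1cccc(O)c1OC | starting material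
2 | 1,2-dimethoxy-3-(methoxymethoxy)benzene | COCOc1cccc(OC)c1OC | intermediate
3 | 2-[3,4-dimethoxy-5-(methoxymethoxy)phenyl]-4,4,5,5-tetramethyl-1,3,2-dioxaborolane | COCOc1cc(B2OC(C)(C)C(C)(C)O2)cc(OC)c1OC | intermediate
4 | 3-hydroxy-4H-pyran-4-one (pyromeconic acid) | O=c1ccocc1O | starting material
5 | 2-bromo-3-hydroxy-4H-pyran-4-one | O=c1ccoc(Br)c1O | intermediate
6 | 2-bromo-3-(methoxymethoxy)-4H-pyran-4-one | COCOc1c(Br)occc1=O | intermediate
7 | 2-[3,4-dimethoxy-5-(methoxymethoxy)phenyl]-3-(methoxymethoxy)-4H-pyran-4-one | COCOc1cc(-c2occc(=O)c2OCOC)cc(OC)c1OC | intermediate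
8 | dimethyl squarate (3,4-dimethoxycyclobut-3-ene-1,2-dione) | COC1=C(OC)C(=O)C1=O | starting material
9 | 6-lithio derivative of 7 (lithium on pyranone C6) | [Li]c1cc(=O)c(OCOC)c(-c2cc(OC)c(OC)c(OCOC)c2)o1 | intermediate (not isolated)
10 | lithium 2,3-dimethoxy-4-oxo-1-(pyranon-6-yl)cyclobut-2-en-1-olate, the 1,2-adduct of 9 and 8 (racemic) | [Li+].[O-]C1(c2cc(=O)c(OCOC)c(-c3cc(OC)c(OC)c(OCOC)c3)o2)C(OC)=C(OC)C1=O | intermediate (not isolated)
11 | 2-[3,4-dimethoxy-5-(methoxymethoxy)phenyl]-3-(methoxymethoxy)-6-(1,2,3-trimethoxy-4-oxocyclobut-2-en-1-yl)-4H-pyran-4-one (racemic) | COC1=C(OC)C(OC)(c2cc(=O)c(OCOC)c(-c3cc(OC)c(OC)c(OCOC)c3)o2)C1=O | intermediate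
12 | (Z)-2,3,4-trimethoxy-4-(pyranon-6-yl)buta-1,3-dien-1-one, the dienylketene with the pyranonyl group cis to the ketene | COC(=C=O)/C(OC)=C(OC)\c1cc(=O)c(OCOC)c(-c2cc(OC)c(OC)c(OCOC)c2)o1 | intermediate (not isolated)
13 | 6,7,8-trimethoxy-3-(methoxymethoxy)-2-[3,4-dimethoxy-5-(methoxymethoxy)phenyl]-4aH-chromene-4,5-dione (racemic keto tautomer of 14) | COC1=C(OC)C(OC)=C2OC(c3cc(OC)c(OC)c(OCOC)c3)=C(OCOC)C(=O)C2C1=O | intermediate (not isolated)
14 | 5-hydroxy-6,7,8-trimethoxy-3-(methoxymethoxy)-2-[3,4-dimethoxy-5-(methoxymethoxy)phenyl]-4H-chromen-4-one | COCOc1cc(-c2oc3c(OC)c(OC)c(OC)c(O)c3c(=O)c2OCOC)cc(OC)c1OC | intermediate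
15 | 3,5-dihydroxy-2-(3-hydroxy-4,5-dimethoxyphenyl)-6,7,8-trimethoxy-4H-chromen-4-one (3-demethyldigicitrin) | COc1cc(-c2oc3c(OC)c(OC)c(OC)c(O)c3c(=O)c2O)cc(O)c1OC | target

**Step count and risks**
Total steps: 8. Longest linear sequence: 6 steps (steps 3, 4, 5, 6, 7, 8; the branch through steps 1 and 2 is equally long).

Steps most likely to fail:

1. Step 6 (proposed new method). Deprotonation may also occur at C5 beside the carbonyl group, the lithiated pyranone may add to unmetalated 7, and MeOTf may alkylate the pyranone carbonyl oxygen in competition with the alkoxide. The fallback uses known reaction types and separates metalation, addition and methylation; it sets out from 7 and returns at 11. Compound 7 would be zincated beside the ring oxygen with TMP2Zn·2MgCl2·2LiCl (TMP = 2,2,6,6-tetramethylpiperidide; THF, −30 °C), a base type used for metalation of chromones at that position, and the zinc species quenched with I2 to give 2-[3,4-dimethoxy-5-(methoxymethoxy)phenyl]-6-iodo-3-(methoxymethoxy)-4H-pyran-4-one F1. Iodine–magnesium exchange (iPrMgCl·LiCl, THF, −40 °C), addition of the Grignard reagent to 8 and NH4Cl work-up would give the carbinol 6-(1-hydroxy-2,3-dimethoxy-4-oxocyclobut-2-en-1-yl)-2-[3,4-dimethoxy-5-(methoxymethoxy)phenyl]-3-(methoxymethoxy)-4H-pyran-4-one F2. MeI/Ag2O (MeCN, rt) would then methylate the tertiary alcohol to give 11.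

2. Step 7. The 6π closure onto the pyranone double bond may be slower than loss of the dienylketene to oligomers or to acylation of phenol already formed, and the hot, electron-rich phenol may be oxidised by traces of air. The fallback moves the differentiation of the oxygens to after the ring expansion; it sets out from 7 and returns at 14. The adduct of 9 and 8 would be protonated (NH4Cl) instead of methylated, giving carbinol F2, whose free hydroxyl should allow ring opening at lower temperature (toluene, 80–100 °C, Ar). The product would be the hydroquinone 5,8-dihydroxy-6,7-dimethoxy-3-(methoxymethoxy)-2-[3,4-dimethoxy-5-(methoxymethoxy)phenyl]-4H-chromen-4-one F3. Without exposure to air, Me2SO4 (1.05 equiv)/K2CO3 in acetone should methylate only the 8-OH, the 5-OH being held in a hydrogen bond to the C4 carbonyl, to give 14.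

3. Step 5. Displacement of the vinylogous acyl bromide by hydroxide or phosphate and opening of the pyranone ring by aqueous base may outrun transmetalation, and the electron-rich boronate may lose boron by protonolysis. The fallback reverses the polarity of the coupling and needs no bromopyranone; it sets out from 4 and 3, bypasses steps 3 and 4, and returns at 7. Compound 4 would be protected (MOMCl, iPr2NEt) as 3-(methoxymethoxy)-4H-pyran-4-one F4. Boronate 3 would be converted by bromodeboronation (CuBr2, MeOH/H2O, 80 °C) into 5-bromo-1,2-dimethoxy-3-(methoxymethoxy)benzene F5. F4 would be metalated at C2, the C–H flanked by the ring oxygen and the MOM ether (LiTMP, THF, −78 °C, then ZnCl2), and coupled with F5 under Negishi conditions (Pd(PPh3)4, THF, 60 °C) to give 7.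

**Further compounds**
F1 | step 6 | 2-[3,4-dimethoxy-5-(methoxymethoxy)phenyl]-6-iodo-3-(methoxymethoxy)-4H-pyran-4-one | COCOc1cc(-c2oc(I)cc(=O)c2OCOC)cc(OC)c1OC
F2 | step 6 | 6-(1-hydroxy-2,3-dimethoxy-4-oxocyclobut-2-en-1-yl)-2-[3,4-dimethoxy-5-(methoxymethoxy)phenyl]-3-(methoxymethoxy)-4H-pyran-4-one (racemic) | COC1=C(OC)C(O)(c2cc(=O)c(OCOC)c(-c3cc(OC)c(OC)c(OCOC)c3)o2)C1=O
F3 | step 7 | 5,8-dihydroxy-6,7-dimethoxy-3-(methoxymethoxy)-2-[3,4-dimethoxy-5-(methoxymethoxy)phenyl]-4H-chromen-4-one | COCOc1cc(-c2oc3c(O)c(OC)c(OC)c(O)c3c(=O)c2OCOC)cc(OC)c1OC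
F4 | step 5 | 3-(methoxymethoxy)-4H-pyran-4-one | COCOc1coccc1=O
F5 | step 5 | 5-bromo-1,2-dimethoxy-3-(methoxymethoxy)benzene | COCOc1cc(Br)cc(OC)c1OC
A1 | direct plan | 2-(benzyloxy)-6-bromo-3,4,5-trimethoxybenzaldehyde | COc1c(Br)c(C=O)c(OCc2ccccc2)c(OC)c1OC
A2 | direct plan | 1-[3-(benzyloxy)-4,5-dimethoxyphenyl]-2-diazoethan-1-one | COc1cc(C(=O)C=[N+]=[N-])cc(OCc2ccccc2)c1OC
A3 | direct plan | 2-(benzyloxy)-1-[3-(benzyloxy)-4,5-dimethoxyphenyl]ethan-1-one | COc1cc(C(=O)COCc2ccccc2)cc(OCc2ccccc2)c1OC
A4 | direct plan | 2-(benzyloxy)-1-[2-(benzyloxy)-6-bromo-3,4,5-trimethoxyphenyl]-3-[3-(benzyloxy)-4,5-dimethoxyphenyl]propane-1,3-dione (racemic) | COc1cc(C(=O)C(OCc2ccccc2)C(=O)c2c(Br)c(OC)c(OC)c(OC)c2OCc2ccccc2)cc(OCc2ccccc2)c1OC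
A5 | direct plan | 3,5-bis(benzyloxy)-2-[3-(benzyloxy)-4,5-dimethoxyphenyl]-6,7,8-trimethoxy-4H-chromen-4-one | COc1cc(-c2oc3c(OC)c(OC)c(OC)c(OCc4ccccc4)c3c(=O)c2OCc2ccccc2)cc(OCc2ccccc2)c1OC
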